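## Structural features

The target is a 2,3-dihydro-1-benzofuran whose benzene ring is a fully substituted acylphloroglucinol: O1 sits on C7a, hydroxyls on C4 and C6, an acetyl group on C5 between them, the ring CH2 (C3) on C3a and a CH2 bridge on C7. That bridge ends at C3 of a 6-ethyl-4-hydroxy-5-methyl-2H-pyran-2-one, so two enolic rings are joined through one carbon. The only stereocentre is C2 (R). It has no stereogenic neighbour: it is flanked by the benzylic C3, by O1 and by the 1,1-disubstituted alkene carbon of a 6-methylhepta-1,5-dien-2-yl chain. The fragile features are the allylic aryl ether bond C2–O1 (ionised by strong acid or zerovalent palladium), the two alkenes (no hydrogenolysis, no strong electrophiles), the electron-rich phenol and pyranone enols, and the doubly activated CH2 bridge, which can exchange to symmetrical dimers. The real difficulty is threefold: fixing the absolute configuration of an isolated oxygenated carbon that carries a branched diene, telling three phenolic oxygens apart so that only the one para to the acetyl group closes the furan ring, and making an unsymmetrical methylene bridge. The key step uses the fact that C2 bears both the CH2 leading to arene carbon C3a and the alkenyl carbon of the diene, with a heteroatom on the same carbon. This is the pattern left at the boron-bearing carbon when an aryl electrophile induces alkenyl migration in a vinylboron ate complex; the boron is then exchanged for oxygen.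

## Logic of the disconnections

**23 to 16 and 20.** Both bonds of the bridging CH2 in 23 are cut (arene C7–CH2 and CH2–C3 of the pyranone ring). Both termini are nucleophilic carbons, so a formaldehyde-level electrophile can join them. This halves the molecule and puts the bridge-forming event last, under nearly neutral conditions. The forward step must favour the cross product over the two symmetrical dimers. Hence 20 is first converted into 21, and 22 is released only in the presence of 16, whose C7 is the single free arene position.

**16 to 15 to 14.** The two chelated phenols of 16 are masked again (15), and the O1–C2 bond is cut to give 14. A 5-exo SN2 closure by the phenol on an activated secondary alcohol forms the ring and inverts C2, so an S alcohol is needed for the R ether. The ring is thereby exchanged for an open-chain allylic alcohol. The demand is regiochemical: the oxygen on the other side of the side chain is equally well placed for ring closure, so it must stay protected while the para oxygen is free. This calls for two orthogonal protecting groups (acetal on the ortho oxygens, silyl on the para oxygen).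

**14 to 13 to 12.** The silyl ether is restored (13) and the C2–O bond is traced back to a C2–B bond (12). Oxidation of a secondary boronic ester is stereoretentive and leaves the allylic system in place. The demand is that alkaline peroxide spares the aryl silyl ether, the acetals and the aryl ketone. For this reason the silyl group is triisopropylsilyl and not tert-butyldimethylsilyl: an aryl tert-butyldimethylsilyl ether is easily cleaved by hydroxide or hydroperoxide, which would expose a para-acyl phenoxide to the oxidant.

**12 to 4 and 11.** Two bonds are cut at once: C3a–C3 (aryl–CH2) and C2–C(alkenyl). What remains is an aryl iodide, a vinyl group and a dienyl group, the last two held on one boron atom. This is the largest simplification in the plan: three simple fragments, two C–C bonds and the stereocentre in one operation, with the 1,1-disubstituted alkene arriving intact. The demands are that palladium engages the unsubstituted vinyl group so that the branched alkenyl group migrates, that the chiral ligand delivers the S boronate, and that a doubly ortho-substituted aryl iodide is accepted.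

**11 to 8 and 10; 8 to 6 to 5; 10 to 9.** The B–C(vinyl) bond of 11 is cut, giving a purified alkenyl boronic ester and halide-free vinyllithium. Adding crude 7 to a vinyl boronic ester would give the same borate in fewer steps. It would, however, carry one equivalent of lithium arenesulfinate and any excess butyllithium into the catalytic step, where sulfinate can occupy the cationic palladium centre and butyllithium would form a competing butyl borate. Trapping 7 as 8 and purifying it removes both. 8 comes from 6 by Shapiro reaction and borylation, and 6 from 5 by condensation. The demand is regioselective lithiation on the methyl side of the hydrazone.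

**4 to 3 to 2 to 1.** The C–I bond, the two acetal O–C bonds and the O–Si bond are removed in turn. 3 has a mirror plane through the acetyl and silyloxy carbons, so its two free ring positions are equivalent and mono-iodination has no regiochemical question. In 1 the para hydroxyl is the only one outside the acetyl chelate and is silylated first. The demands are mono-iodination only, and a silyl ether that survives full deprotonation of the chelated phenols.

**20 to 19 to 17 and 18.** The lactone O–C(=O) bond is opened to the 3,5-dioxo ester 19, and the bond between C4 and C5 of its chain is cut to give a β-keto ester dianion and an acyl donor. Both partners are small commercial compounds. The demand is acylation at the γ-carbon of the dianion and not at oxygen, which a Weinreb amide favours.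

## Other disconnections considered

**Alternative 1:** The cut runs through C3a–C3 and C7a–O1, so the whole dihydrofuran ring is removed at once. It leaves aryl iodide A2 (iodine on the future C7a, para to the acetyl group) and the enantiopure epoxide A3.

- Forward key step: palladium with a strained bicyclic alkene as transient mediator (Catellani manifold) would palladate the C–H ortho to iodine, and the palladacycle would open A3 at its CH2 terminus. After loss of the mediator the alkoxide would couple at the ipso carbon to give A1, with the epoxide stereocentre untouched.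
- In its favour: the ring, the C–C bond and the C–O bond arise in one step, and C2 is never inverted or ionised. On stereochemical security at the ring-closing stage this plan is the better one. It also needs no boron-to-oxygen exchange, desilylation or Mitsunobu step.
- Against it here: A2 needs iodine where 1 carries oxygen, so the arene must come from a different and less accessible starting material. Both C–H bonds ortho to iodine in A2 are flanked by alkoxy groups, which slows palladation, and without an ortho blocking group the second ortho position may react before the mediator leaves. A3 must be made separately as one enantiomer. The 1,1-disubstituted alkene is absent from A1: the ketal must be hydrolysed to ketone A4 and then methylenated to reach 16, next to an epimerisable α-aryloxy stereocentre and in the presence of the acetyl group.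
- Comparison: in convergence the two plans are equal (arene plus a C8 unit). Mechanistically the alternative rests on C–H functionalisation at a hindered site and the chosen plan on alkene capture by a hindered arylpalladium species, so neither key event is clearly safer. In step economy the alternative is ahead after its key step but behind before it (A2 and A3) and through the late methylenation. It also puts the stereocentre at risk at A4, which the chosen plan avoids by bringing the alkene in from 5.

**Alternative 2:** The cut is through the pyranone bonds C3–C4 and O1–C2 (pyranone numbering). It leaves the siloxyalkyne A6, a three-carbon arm on arene C7, and the acylketene A8, released thermally from dioxinone A7.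

- Forward key step: A8 would add across the ynol ether. The alkyne carbon bearing the arylmethyl group attacks the ketene carbon and the acyl oxygen closes on the siloxy carbon, giving A5. Desilylation with tautomerisation, then removal of the two acetates, would give 23.
- In its favour: the bridging carbon is in place before the pyranone exists, so no symmetrical dimers can form. On this point it is better than step 13. The cycloaddition is neutral and its regiochemistry follows from the polarisation of the ynol ether.
- Against it here: A6 needs a propargylic arm and an ynol silyl ether on a fully substituted arene that carries aryl acetates and an aryl ketone. The usual access, ester-to-ynolate homologation with strong base, is poorly compatible with these groups. The siloxyalkyne is hydrolytically labile and A8 can dimerise. The plan does not touch C2, so A6 would still have to come from 16 or a close relative, and the stereochemical problem is unchanged.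
- Comparison: structurally it is equal in what it leaves for the dihydrobenzofuran half. Mechanistically it is a regio-defined cycloaddition against an ionic three-component coupling. In step economy it is clearly longer: arm installation, homologation, silylation, cycloaddition and two deprotections, against one step from 16 and 20.

**Alternative 3:** The cut is through the pyranone bonds C4–C5 and O1–C2. Pyranone C2, C3 and C4 and the bridge come from the dihydrocoumarin acid chloride A10, annulated across O6 and C7 of the arene. C5 and C6, with their methyl and ethyl groups, come from A12.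

- Forward key step: loss of HCl from A10 would give acylketene A11. C-acylation of the enol of A12 forms C4–C5, and the new enol oxygen then opens the aryl lactone by acyl substitution. This closes the pyranone and frees the C6 phenol, giving A9, one deacetylation from 23.
- In its favour: the bridge position is fixed in advance, so no dimers can form. The lactone serves as activating group and as traceless protection of the C6 hydroxyl, and A12 is the simplest possible source of the ethyl and methyl end. A9 is as close to 23 as 16 is. On these points it is equal or better.
- Against it here: A10 requires the C4 and C6 hydroxyls to be told apart (one acetylated, one lactonised), which the chosen route never has to do. It also needs a one-carbon functionalisation of C7 and a malonate-type annulation and reduction, several steps on the sensitive bicycle. Acylketenes usually add to ketone carbonyls as heterodienes to give dioxinones, so C-acylation of the small enol population of A12 must win, and A11 can dimerise.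
- Comparison: as with alternative 2, C2 is not addressed. The step count is higher than making 20 in one step and coupling in one more. The uncertainty between carbon and carbonyl capture of A11 is larger than that of the Mannich-type coupling.

Key step: step 7

Remarks on the chemistry:
- Commercial 1 is sold as a hydrate and is taken as dried before step 1.
- The ligand L of step 7 is (Sp,Sp)-1,1′-bis[bis(4-methoxy-3,5-dimethylphenyl)phosphino]-2,2′-bis[(R)-α-(dimethylamino)benzyl]ferrocene (MandyPhos type) or its mirror image. The antipode is chosen so that 12 is S, and the assignment should be confirmed at 13 by Mosher ester analysis.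
- Descriptors were checked. 12 and 13 are S (the alkenyl carbon outranks CH2Ar, which outranks boron), and SN2 closure turns this into R in 15, 16 and 23.

## Route

Step 1
Reactants: 1 2,4,6-trihydroxyacetophenone
Product: 2 1-[2,6-dihydroxy-4-(triisopropylsilyloxy)phenyl]ethanone
Conditions: TIPSCl (1.05 equiv), imidazole, DMF, 0 °C
Reagents that add atoms: chlorotriisopropylsilane, CC(C)[Si](Cl)(C(C)C)C(C)C
Why: The C4 hydroxyl is the only one outside the acetyl hydrogen-bond chelate and is the most acidic and least hindered, so one equivalent of a bulky silyl chloride should silylate it selectively (silyl ether formation).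

Step 2
Reactants: 2 1-[2,6-dihydroxy-4-(triisopropylsilyloxy)phenyl]ethanone
Product: 3 1-[2,6-bis(methoxymethoxy)-4-(triisopropylsilyloxy)phenyl]ethanone
Conditions: NaH (2.5 equiv), MOMCl (2.6 equiv), THF/DMF, 0 °C
Reagents that add atoms: chloromethyl methyl ether, COCCl
Why: Full deprotonation with NaH breaks the chelates so that both ortho phenoxides undergo Williamson-type O-alkylation; the aryl triisopropylsilyl ether resists phenoxide-mediated silyl transfer far better than a tert-butyldimethylsilyl ether would.

Step 3
Reactants: 3 1-[2,6-bis(methoxymethoxy)-4-(triisopropylsilyloxy)phenyl]ethanone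
Product: 4 1-[3-iodo-2,6-bis(methoxymethoxy)-4-(triisopropylsilyloxy)phenyl]ethanone
Conditions: NIS (1.05 equiv), DMF, 0 °C to rt, dark
Reagents that add atoms: N-iodosuccinimide, O=C1CCC(=O)N1I
Why: Electrophilic aromatic iodination of a tri-oxygenated ring whose acetyl group is twisted out of conjugation; C3 and C5 are equivalent by symmetry, so mono-iodination can give only one regioisomer, and the first iodine slows the second.

Step 4
Reactants: 5 6-methylhept-5-en-2-one
Product: 6 N'-[(2E)-6-methylhept-5-en-2-ylidene]-2,4,6-triisopropylbenzenesulfonohydrazide
Conditions: TrisNHNH2, MeOH, HCl (cat.), rt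
Reagents that add atoms: 2,4,6-triisopropylbenzenesulfonohydrazide, CC(C)c1cc(C(C)C)c(S(=O)(=O)NN)c(C(C)C)c1
Why: Acid-catalysed condensation of the ketone with the sulfonyl hydrazide should give the hydrazone, mainly as the E isomer with the sulfonamide nitrogen syn to the methyl group, which crystallises from the medium.

Step 5
Reactants: 6 N'-[(2E)-6-methylhept-5-en-2-ylidene]-2,4,6-triisopropylbenzenesulfonohydrazide
Product: 8 4,4,5,5-tetramethyl-2-(6-methylhepta-1,5-dien-2-yl)-1,3,2-dioxaborolane, via dienyllithium 7 (not isolated)
Conditions: n-BuLi (2.05 equiv), THF, −78 °C then 0 °C; i-PrOBpin, −78 °C to rt; H2O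
Reagents that add atoms: 2-isopropoxy-4,4,5,5-tetramethyl-1,3,2-dioxaborolane, CC(C)OB1OC(C)(C)C(C)(C)O1
Why: Shapiro reaction: the dianion forms by deprotonation of the methyl group syn to the sulfonamide nitrogen and loses sulfinate and N2 to give the 2-lithio-1-alkene 7 regioselectively; borylation and loss of isopropoxide give the alkenyl boronic ester, which is purified free of sulfinate and butyllithium residues.

Step 6
Reactants: 9 tetraethenylstannane Sn(CH=CH2)4
Product: 10 ethenyllithium (vinyllithium)
Conditions: n-BuLi (4 equiv), pentane, rt; filtration under Ar; solid dissolved in Et2O and titrated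
Reagents that add atoms: n-butyllithium, [Li]CCCC
Why: Tin–lithium exchange is driven by precipitation of vinyllithium from pentane; collecting the solid gives a reagent free of halide and of tin residues, as the cationic palladium step requires.

Step 7
Reactants: 4 1-[3-iodo-2,6-bis(methoxymethoxy)-4-(triisopropylsilyloxy)phenyl]ethanone; 8 4,4,5,5-tetramethyl-2-(6-methylhepta-1,5-dien-2-yl)-1,3,2-dioxaborolane; 10 ethenyllithium
Product: 12 1-[2,6-bis(methoxymethoxy)-3-[(2S)-7-methyl-3-methylidene-2-(4,4,5,5-tetramethyl-1,3,2-dioxaborolan-2-yl)oct-6-en-1-yl]-4-(triisopropylsilyloxy)phenyl]ethanone, via lithium borate 11 (not isolated)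
Conditions: 8 + 10 (1:1, 1.3 equiv), THF, 0 °C to rt; then 4, Pd(OAc)2 (5 mol %), L (6 mol %), KOTf (2 equiv), THF, 60 °C
Reagents that add atoms: none
Why: Zerovalent palladium inserts into the C–I bond of 4 and KOTf removes iodide as KI, leaving a cationic arylpalladium species with a free site. This species binds the unsubstituted vinyl group of 11; π-activation triggers an anti 1,2-shift of the dienyl group from boron to the boron-bearing carbon while palladium bonds the terminal CH2, and reductive elimination then forms the aryl–CH2 bond. The closest known reaction type is the enantioselective conjunctive cross-coupling of bis(alkenyl)borates with aryl electrophiles to give α-chiral allylic boronic esters, with a triflate salt as halide scavenger. No ring is closed. The new stereocentre is set in the metallate shift: the chiral bis(phosphine) selects the face of the vinyl group that palladium binds and the migrating group arrives on the opposite face, so the choice of ligand antipode fixes S. The step needs chemoselectivity between the two alkenyl groups, secured by the α-branch of the dienyl group, which keeps palladium on the unhindered vinyl group and makes the dienyl group the one that migrates; the remote trisubstituted alkene is too hindered to bind. Direct alkenyl transfer and β-hydride elimination should be held back by the chelating ligand, and the twisted acetyl group, the acetals and the silyl ether are inert to the non-basic borate.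

Step 8
Reactants: 12 1-[2,6-bis(methoxymethoxy)-3-[(2S)-7-methyl-3-methylidene-2-(4,4,5,5-tetramethyl-1,3,2-dioxaborolan-2-yl)oct-6-en-1-yl]-4-(triisopropylsilyloxy)phenyl]ethanone
Product: 13 1-[3-[(2S)-2-hydroxy-7-methyl-3-methylideneoct-6-en-1-yl]-2,6-bis(methoxymethoxy)-4-(triisopropylsilyloxy)phenyl]ethanone
Conditions: H2O2 (30% aq), NaOH (2 M aq), THF, 0 °C
Reagents that add atoms: hydrogen peroxide, OO
Why: Hydroperoxide adds to boron and carbon migrates from boron to oxygen with retention and without allylic transposition (boronic ester oxidation), so S-12 should give S-13; the hindered aryl ketone, the acetals and the triisopropylsilyl ether are stable at 0 °C.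

Step 9
Reactants: 13 1-[3-[(2S)-2-hydroxy-7-methyl-3-methylideneoct-6-en-1-yl]-2,6-bis(methoxymethoxy)-4-(triisopropylsilyloxy)phenyl]ethanone
Product: 14 1-[4-hydroxy-3-[(2S)-2-hydroxy-7-methyl-3-methylideneoct-6-en-1-yl]-2,6-bis(methoxymethoxy)phenyl]ethanone
Conditions: TBAF, AcOH, THF, 0 °C
Reagents that add atoms: none
Why: Fluoride cleaves the aryl O–Si bond selectively (silyl ether cleavage); acetic acid buffers the liberated phenoxide, and the acetals and the allylic alcohol are untouched.

Step 10
Reactants: 14 1-[4-hydroxy-3-[(2S)-2-hydroxy-7-methyl-3-methylideneoct-6-en-1-yl]-2,6-bis(methoxymethoxy)phenyl]ethanone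
Product: 15 1-[(2R)-4,6-bis(methoxymethoxy)-2-(6-methylhepta-1,5-dien-2-yl)-2,3-dihydro-1-benzofuran-5-yl]ethanone
Conditions: PPh3, DIAD, THF, 0 °C to rt
Reagents that add atoms: none
Why: Intramolecular Mitsunobu etherification: the acidic phenol para to the acetyl group displaces the oxyphosphonium of the secondary allylic alcohol in a 5-exo-tet SN2 closure with inversion, turning S at C2 into R; the other oxygen next to the side chain is blocked as its acetal, so only one ring can form.

Step 11
Reactants: 15 1-[(2R)-4,6-bis(methoxymethoxy)-2-(6-methylhepta-1,5-dien-2-yl)-2,3-dihydro-1-benzofuran-5-yl]ethanone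
Product: 16 1-[(2R)-4,6-dihydroxy-2-(6-methylhepta-1,5-dien-2-yl)-2,3-dihydro-1-benzofuran-5-yl]ethanone
Conditions: HCl (aq 3 M)/MeOH, rt
Reagents that add atoms: none
Why: Acid-catalysed acetal exchange with methanol removes both methoxymethyl groups, each activated by the neighbouring acetyl carbonyl, under conditions mild enough to leave the allylic aryl ether at C2 and both alkenes intact.

Step 12
Reactants: 17 ethyl 3-oxopentanoate; 18 N-methoxy-N-methylpropanamide
Product: 20 6-ethyl-4-hydroxy-5-methyl-2H-pyran-2-one, via dioxo ester 19 (not isolated)
Conditions: NaH, THF, 0 °C; n-BuLi, 0 °C; 18, −78 to 0 °C; aq HCl; crude 19, DBU, toluene, reflux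
Reagents that add atoms: none
Why: The β-keto ester dianion is acylated at its γ-carbon by the Weinreb amide (dianion acylation), and the 3,5-dioxo ester then lactonises through the enol oxygen of the terminal ketone (6-exo-trig acyl substitution) to the 4-hydroxy-2-pyranone.

Step 13
Reactants: 20 6-ethyl-4-hydroxy-5-methyl-2H-pyran-2-one; 16 1-[(2R)-4,6-dihydroxy-2-(6-methylhepta-1,5-dien-2-yl)-2,3-dihydro-1-benzofuran-5-yl]ethanone
Product: 23 3-{[(2R)-5-acetyl-4,6-dihydroxy-2-(6-methylhepta-1,5-dien-2-yl)-2,3-dihydro-1-benzofuran-7-yl]methyl}-6-ethyl-4-hydroxy-5-methyl-2H-pyran-2-one, via Mannich base 21 (not isolated), via methylidene dione 22 (not isolated)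
Conditions: 20, CH2=NMe2+ I− (1.0 equiv), MeCN, rt; then 16, 60 °C
Reagents that add atoms: N,N-dimethylmethyleneiminium iodide (Eschenmoser's salt), C=[N+](C)C.[I-]
Why: Mannich reaction at C3 of the pyranone, its only enolic carbon, gives 21, which loses dimethylamine on warming to the Michael acceptor 22; this is captured by C7 of 16, the only free and most nucleophilic arene carbon, in a Friedel–Crafts-type conjugate addition with rearomatisation, and preforming 21 before 16 is added limits symmetrical dimers.

## Compound list

1 | 2,4,6-trihydroxyacetophenone | CC(=O)c1c(O)cc(O)cc1O | starting material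
2 | 1-[2,6-dihydroxy-4-(triisopropylsilyloxy)phenyl]ethanone | CC(=O)c1c(O)cc(O[Si](C(C)C)(C(C)C)C(C)C)cc1O | intermediate
3 | 1-[2,6-bis(methoxymethoxy)-4-(triisopropylsilyloxy)phenyl]ethanone | CC(=O)c1c(OCOC)cc(O[Si](C(C)C)(C(C)C)C(C)C)cc1OCOC | intermediate
4 | 1-[3-iodo-2,6-bis(methoxymethoxy)-4-(triisopropylsilyloxy)phenyl]ethanone | CC(=O)c1c(OCOC)cc(O[Si](C(C)C)(C(C)C)C(C)C)c(I)c1OCOC | intermediate
5 | 6-methylhept-5-en-2-one (sulcatone) | CC(=O)CCC=C(C)C | starting material
6 | N'-[(2E)-6-methylhept-5-en-2-ylidene]-2,4,6-triisopropylbenzenesulfonohydrazide | C/C(CCC=C(C)C)=N\NS(=O)(=O)c1c(C(C)C)cc(C(C)C)cc1C(C)C | intermediate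
7 | 2-lithio-6-methylhepta-1,5-diene | [Li]C(=C)CCC=C(C)C | intermediate
8 | 4,4,5,5-tetramethyl-2-(6-methylhepta-1,5-dien-2-yl)-1,3,2-dioxaborolane | C=C(CCC=C(C)C)B1OC(C)(C)C(C)(C)O1 | intermediate
9 | tetraethenylstannane | C=C[Sn](C=C)(C=C)C=C | starting material
10 | ethenyllithium (vinyllithium) | [Li]C=C | intermediate
11 | lithium ethenyl(6-methylhepta-1,5-dien-2-yl)(pinacolato)borate | [Li+].C=C[B-]1(OC(C)(C)C(C)(C)O1)C(=C)CCC=C(C)C | intermediate
12 | 1-[2,6-bis(methoxymethoxy)-3-[(2S)-7-methyl-3-methylidene-2-(4,4,5,5-tetramethyl-1,3,2-dioxaborolan-2-yl)oct-6-en-1-yl]-4-(triisopropylsilyloxy)phenyl]ethanone | C=C(CCC=C(C)C)[C@@H](B1OC(C)(C)C(C)(C)O1)Cc1c(O[Si](C(C)C)(C(C)C)C(C)C)cc(OCOC)c(C(C)=O)c1OCOC | intermediate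
13 | 1-[3-[(2S)-2-hydroxy-7-methyl-3-methylideneoct-6-en-1-yl]-2,6-bis(methoxymethoxy)-4-(triisopropylsilyloxy)phenyl]ethanone | C=C(CCC=C(C)C)[C@@H](O)Cc1c(O[Si](C(C)C)(C(C)C)C(C)C)cc(OCOC)c(C(C)=O)c1OCOC | intermediate
14 | 1-[4-hydroxy-3-[(2S)-2-hydroxy-7-methyl-3-methylideneoct-6-en-1-yl]-2,6-bis(methoxymethoxy)phenyl]ethanone | C=C(CCC=C(C)C)[C@@H](O)Cc1c(O)cc(OCOC)c(C(C)=O)c1OCOC | intermediate
15 | 1-[(2R)-4,6-bis(methoxymethoxy)-2-(6-methylhepta-1,5-dien-2-yl)-2,3-dihydro-1-benzofuran-5-yl]ethanone | C=C(CCC=C(C)C)[C@H]1Cc2c(OCOC)c(C(C)=O)c(OCOC)cc2O1 | intermediate
16 | 1-[(2R)-4,6-dihydroxy-2-(6-methylhepta-1,5-dien-2-yl)-2,3-dihydro-1-benzofuran-5-yl]ethanone | C=C(CCC=C(C)C)[C@H]1Cc2c(O)c(C(C)=O)c(O)cc2O1 | intermediate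
17 | ethyl 3-oxopentanoate | CCC(=O)CC(=O)OCC | starting material
18 | N-methoxy-N-methylpropanamide | CCC(=O)N(C)OC | starting material
19 | ethyl 4-methyl-3,5-dioxoheptanoate (racemic, enolised) | CCC(=O)C(C)C(=O)CC(=O)OCC | intermediate
20 | 6-ethyl-4-hydroxy-5-methyl-2H-pyran-2-one | CCc1oc(=O)cc(O)c1C | intermediate
21 | 3-[(dimethylamino)methyl]-6-ethyl-4-hydroxy-5-methyl-2H-pyran-2-one (formed as its hydroiodide) | CCc1oc(=O)c(CN(C)C)c(O)c1C | intermediate
22 | 6-ethyl-5-methyl-3-methylidene-2H-pyran-2,4(3H)-dione | CCC1=C(C)C(=O)C(=C)C(=O)O1 | intermediate
23 | 3-{[(2R)-5-acetyl-4,6-dihydroxy-2-(6-methylhepta-1,5-dien-2-yl)-2,3-dihydro-1-benzofuran-7-yl]methyl}-6-ethyl-4-hydroxy-5-methyl-2H-pyran-2-one | C=C(CCC=C(C)C)[C@H]1Cc2c(O)c(C(C)=O)c(O)c(Cc3c(O)c(C)c(CC)oc3=O)c2O1 | target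

## Step count and least certain steps

Total: 13 steps. Longest linear sequence: 9 steps (1, 2, 3, 7, 8, 9, 10, 11, 13). Steps 4 to 6 and step 12 are side branches.

**Step 7 (key step).** The likeliest failure is slow capture of the vinyl borate by the crowded arylpalladium cation, which carries an acetal oxygen and a silyloxy group on either side. Direct alkenyl transfer, protodeiodination or catalyst decay could then take over. Chelation of the neighbouring acetal oxygen may block the site needed for alkene binding, and facial selectivity may be lower than with unhindered aryl groups.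

Fallback, setting out from 4 and returning at 13, all by known chemistry: Suzuki–Miyaura allylation of 4 with allylboronic acid pinacol ester (PdCl2(dppf), CsF, THF, reflux) would give 1-[2,6-bis(methoxymethoxy)-3-(prop-2-en-1-yl)-4-(triisopropylsilyloxy)phenyl]ethanone F1. Lemieux–Johnson cleavage (OsO4 cat., NaIO4, 2,6-lutidine, dioxane/H2O) would give 2-[3-acetyl-2,4-bis(methoxymethoxy)-6-(triisopropylsilyloxy)phenyl]acetaldehyde F2. Addition of 7, generated from 6 as in step 5 and transmetallated with CeCl3 to suppress enolisation (THF, −78 °C), would give racemic 1-[3-(2-hydroxy-7-methyl-3-methylideneoct-6-en-1-yl)-2,6-bis(methoxymethoxy)-4-(triisopropylsilyloxy)phenyl]ethanone F3. Dess–Martin oxidation would give the enone 1-[3-acetyl-2,4-bis(methoxymethoxy)-6-(triisopropylsilyloxy)phenyl]-7-methyl-3-methylideneoct-6-en-2-one F4. Corey–Bakshi–Shibata reduction ((R)-2-methyl-CBS-oxazaborolidine, catecholborane, toluene, −78 °C) would then return 13; the catalyst antipode is chosen on the premise that the α-branched alkenyl group acts as the larger substituent, and the hindered aryl ketone should react more slowly.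

**Step 13.** The likeliest failure is competing homodimerisation: 22 can be captured by a second molecule of 20, and any free iminium salt can aminomethylate 16 and lead to the bis-arene. Both nucleophiles are of similar reactivity.

Fallback, setting out from 16 and returning at 23: the polarity of the partners is reversed. Mannich reaction of 16 with CH2=NMe2+ I− (CH2Cl2, rt) would give 1-[(2R)-7-[(dimethylamino)methyl]-4,6-dihydroxy-2-(6-methylhepta-1,5-dien-2-yl)-2,3-dihydro-1-benzofuran-5-yl]ethanone F5. Heating F5 with 20 (dioxane, 90 °C) would release dimethylamine and an ortho-quinone methide on the arene side, which C3 of 20 captures to give 23.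

**Step 10.** The likeliest failure is elimination of the allylic oxyphosphonium towards the conjugated diene (the benzylic C3 hydrogens are available), or ionisation of this allylic leaving group with loss of stereochemical integrity.

Fallback, setting out from 13 and returning at 15, bypassing 14: mesylation (MsCl, Et3N, CH2Cl2, −20 °C) would give (2S)-1-[3-acetyl-2,4-bis(methoxymethoxy)-6-(triisopropylsilyloxy)phenyl]-7-methyl-3-methylideneoct-6-en-2-yl methanesulfonate F6. Treatment with TBAF (THF, 0 °C) would unmask the phenoxide, which displaces the mesylate in a 5-exo-tet SN2 closure with inversion to give 15.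

**Step 5.** The likeliest failure is quenching of 7 by solvent or by incompletely dried hydrazone before borylation, or incomplete fragmentation of the dianion. Either lowers the amount of boronic ester and leaves diene by-products.

Fallback, setting out from 5 and returning at 8: kinetic enolisation on the methyl side (LiN(i-Pr)2, THF, −78 °C) and trapping with PhNTf2 would give 6-methylhepta-1,5-dien-2-yl trifluoromethanesulfonate F7. Miyaura borylation (B2pin2, PdCl2(PPh3)2, PPh3, KOPh, toluene, 50 °C) would then give 8.

**Step 3.** The likeliest failure is sluggish substitution at a position flanked by an acetal and a bulky silyloxy group, with over-iodination at the second equivalent position or acid-promoted acetal loss if the reaction is forced.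

Fallback, setting out from 2 and returning at 4: the order is reversed. Iodination of the more reactive free diphenol 2 (NIS, CH2Cl2, −20 °C, one equivalent) would give 1-[2,6-dihydroxy-3-iodo-4-(triisopropylsilyloxy)phenyl]ethanone F8. Bis-alkylation as in step 2 (NaH, MOMCl, THF/DMF, 0 °C) would then give 4.

## Further compounds

F1 | step 7 | 1-[2,6-bis(methoxymethoxy)-3-(prop-2-en-1-yl)-4-(triisopropylsilyloxy)phenyl]ethanone | C=CCc1c(O[Si](C(C)C)(C(C)C)C(C)C)cc(OCOC)c(C(C)=O)c1OCOC
F2 | step 7 | 2-[3-acetyl-2,4-bis(methoxymethoxy)-6-(triisopropylsilyloxy)phenyl]acetaldehyde | O=CCc1c(O[Si](C(C)C)(C(C)C)C(C)C)cc(OCOC)c(C(C)=O)c1OCOC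
F3 | step 7 | racemic 1-[3-(2-hydroxy-7-methyl-3-methylideneoct-6-en-1-yl)-2,6-bis(methoxymethoxy)-4-(triisopropylsilyloxy)phenyl]ethanone | C=C(CCC=C(C)C)C(O)Cc1c(O[Si](C(C)C)(C(C)C)C(C)C)cc(OCOC)c(C(C)=O)c1OCOC
F4 | step 7 | 1-[3-acetyl-2,4-bis(methoxymethoxy)-6-(triisopropylsilyloxy)phenyl]-7-methyl-3-methylideneoct-6-en-2-one | C=C(CCC=C(C)C)C(=O)Cc1c(O[Si](C(C)C)(C(C)C)C(C)C)cc(OCOC)c(C(C)=O)c1OCOC
F5 | step 13 | 1-[(2R)-7-[(dimethylamino)methyl]-4,6-dihydroxy-2-(6-methylhepta-1,5-dien-2-yl)-2,3-dihydro-1-benzofuran-5-yl]ethanone | C=C(CCC=C(C)C)[C@H]1Cc2c(O)c(C(C)=O)c(O)c(CN(C)C)c2O1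
F6 | step 10 | (2S)-1-[3-acetyl-2,4-bis(methoxymethoxy)-6-(triisopropylsilyloxy)phenyl]-7-methyl-3-methylideneoct-6-en-2-yl methanesulfonate | C=C(CCC=C(C)C)[C@@H](OS(C)(=O)=O)Cc1c(O[Si](C(C)C)(C(C)C)C(C)C)cc(OCOC)c(C(C)=O)c1OCOC
F7 | step 5 | 6-methylhepta-1,5-dien-2-yl trifluoromethanesulfonate | C=C(CCC=C(C)C)OS(=O)(=O)C(F)(F)F
F8 | step 3 | 1-[2,6-dihydroxy-3-iodo-4-(triisopropylsilyloxy)phenyl]ethanone | CC(=O)c1c(O)cc(O[Si](C(C)C)(C(C)C)C(C)C)c(I)c1O
A1 | alternative 1 | 1-[(2R)-4,6-bis(methoxymethoxy)-2-[2-(4-methylpent-3-en-1-yl)-1,3-dioxolan-2-yl]-2,3-dihydro-1-benzofuran-5-yl]ethanone | CC(C)=CCCC1(OCCO1)[C@H]2Cc3c(OCOC)c(C(C)=O)c(OCOC)cc3O2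
A2 | alternative 1 | 1-[4-iodo-2,6-bis(methoxymethoxy)phenyl]ethanone | CC(=O)c1c(OCOC)cc(I)cc1OCOC
A3 | alternative 1 | 2-(4-methylpent-3-en-1-yl)-2-[(2R)-oxiran-2-yl]-1,3-dioxolane | CC(C)=CCCC1(OCCO1)[C@H]2CO2
A4 | alternative 1 | 1-[(2R)-5-acetyl-4,6-dihydroxy-2,3-dihydro-1-benzofuran-2-yl]-5-methylhex-4-en-1-one | CC(C)=CCCC(=O)[C@H]1Cc2c(O)c(C(C)=O)c(O)cc2O1
A5 | alternative 2 | (2R)-5-acetyl-7-{[6-ethyl-5-methyl-4-oxo-2-(triisopropylsilyloxy)-4H-pyran-3-yl]methyl}-2-(6-methylhepta-1,5-dien-2-yl)-2,3-dihydro-1-benzofuran-4,6-diyl diacetate | C=C(CCC=C(C)C)[C@H]1Cc2c(OC(C)=O)c(C(C)=O)c(OC(C)=O)c(Cc3c(O[Si](C(C)C)(C(C)C)C(C)C)oc(CC)c(C)c3=O)c2O1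
A6 | alternative 2 | (2R)-5-acetyl-2-(6-methylhepta-1,5-dien-2-yl)-7-[3-(triisopropylsilyloxy)prop-2-yn-1-yl]-2,3-dihydro-1-benzofuran-4,6-diyl diacetate | C=C(CCC=C(C)C)[C@H]1Cc2c(OC(C)=O)c(C(C)=O)c(OC(C)=O)c(CC#CO[Si](C(C)C)(C(C)C)C(C)C)c2O1
A7 | alternative 2 | 6-ethyl-2,2,5-trimethyl-4H-1,3-dioxin-4-one | CCC1=C(C)C(=O)OC(C)(C)O1
A8 | alternative 2 | 2-methyl-3-oxopent-1-en-1-one (acylketene) | CCC(=O)C(C)=C=O
A9 | alternative 3 | (2R)-5-acetyl-7-[(6-ethyl-4-hydroxy-5-methyl-2-oxo-2H-pyran-3-yl)methyl]-6-hydroxy-2-(6-methylhepta-1,5-dien-2-yl)-2,3-dihydro-1-benzofuran-4-yl acetate | C=C(CCC=C(C)C)[C@H]1Cc2c(OC(C)=O)c(C(C)=O)c(O)c(Cc3c(O)c(C)c(CC)oc3=O)c2O1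
A10 | alternative 3 | 3-(chlorocarbonyl)dihydrocoumarin annulated across O6 and C7 of the (2R)-5-acetyl-4-acetoxy-2-(6-methylhepta-1,5-dien-2-yl)-2,3-dihydrobenzofuran core (mixture at the lactone α-carbon) | C=C(CCC=C(C)C)[C@H]1Cc2c(OC(C)=O)c(C(C)=O)c3OC(=O)C(C(=O)Cl)Cc3c2O1
A11 | alternative 3 | acylketene derived from A10 by loss of HCl (3-(oxomethylidene)dihydrocoumarin on the same core) | C=C(CCC=C(C)C)[C@H]1Cc2c(OC(C)=O)c(C(C)=O)c3OC(=O)C(=C=O)Cc3c2O1
A12 | alternative 3 | pentan-3-one | CCC(=O)CC
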